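**Retrosynthetic overview**

1. The last bond made is oxindole C3–CH2. A racemic 3-bromo-oxindole serves as an enolonium equivalent (the normally nucleophilic C3 made electrophilic) and is joined to a pyrazinylmethylzinc reagent (an aza-enolate-type donor carbon). A nickel/pybox enantioconvergent Negishi coupling forms the bond and sets C3 (S) in the same step; the O-silyl group falls off on work-up.
2. The bromo-oxindole comes from 7-bromoisatin: reduction of the C3 carbonyl, Stille prenylation, OH to Br.
3. The zinc reagent comes from 5-methoxy-3,6-dimethylpyrazin-2(1H)-one: lateral bromination of the 6-methyl, O-silylation, zinc insertion.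
4. That pyrazinone comes from alanine anhydride: mono-lactim ether, then DDQ aromatisation.
5. Ring order: the oxindole ring is bought intact; the pyrazinone ring is bought as the diketopiperazine and aromatised before the coupling; no ring is closed afterwards.

Assumption: the (R,R) enantiomer of the pybox ligand is taken to give the (S) product; the sense of induction has to be confirmed on the first run, and the (S,S) ligand is used instead if it is the opposite.

**Route**

Step 1
Reactants: 1 7-bromoisatin
Product: 2 rac-7-bromo-3-hydroxyindolin-2-one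
Conditions: NaBH4 (1.0 equiv), EtOH/THF, 0 °C, 30 min; AcOH quench
Reagents that add atoms: none
Why: Chemoselective borohydride reduction of the ketone-like C3 carbonyl (far more electrophilic than the lactam) gives the racemic dioxindole and removes the carbonyl that an allyl-tin reagent could attack in step 2; the new stereocentre is racemic and is replaced later.

Step 2
Reactants: 2 rac-7-bromo-3-hydroxyindolin-2-one, 3 tributyl(3-methylbut-2-en-1-yl)stannane
Product: 4 rac-3-hydroxy-7-(3-methylbut-2-en-1-yl)indolin-2-one
Conditions: Pd(PPh3)4 (5 mol%), DMF, 90 °C, argon; aq. KF work-up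
Reagents that add atoms: tributyl(3-methylbut-2-en-1-yl)stannane (3), CCCC[Sn](CCCC)(CCCC)CC=C(C)C
Why: Stille coupling is base-free, so the free OH and NH are tolerated, and reductive elimination from the π-prenyl palladium intermediate at its unsubstituted terminus gives the linear prenyl arene; no stereocentre is touched.

Step 3
Reactants: 4 rac-3-hydroxy-7-(3-methylbut-2-en-1-yl)indolin-2-one
Product: 5 rac-3-bromo-7-(3-methylbut-2-en-1-yl)indolin-2-one
Conditions: CBr4 (1.3 equiv), then PPh3 (1.25 equiv) in portions, CH2Cl2, 0 °C; rapid silica filtration, store cold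
Reagents that add atoms: carbon tetrabromide, BrC(Br)(Br)Br
Why: The Appel reaction converts the benzylic α-hydroxy lactam into the bromide by displacement on the oxyphosphonium under neutral conditions (no HBr, so the prenyl alkene survives), giving the racemic α-bromo lactam that acts as the enolonium equivalent.

Step 4
Reactants: 6 cyclo(L-Ala-L-Ala)
Product: 7 (3S,6S)-5-methoxy-3,6-dimethyl-3,6-dihydropyrazin-2(1H)-one
Conditions: Me3OBF4 (1.05 equiv), CH2Cl2, rt, 24–48 h; cold aq. NaHCO3
Reagents that add atoms: trimethyloxonium tetrafluoroborate, C[O+](C)C.F[B-](F)(F)F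
Why: Meerwein O-alkylation gives the lactim ether as its HBF4 salt, which deactivates the second amide and so stops at mono-alkylation, and the symmetry of the diketopiperazine removes any regiochemical question; the two stereocentres are irrelevant because step 5 destroys them.

Step 5
Reactants: 7 (3S,6S)-5-methoxy-3,6-dimethyl-3,6-dihydropyrazin-2(1H)-one
Product: 8 5-methoxy-3,6-dimethylpyrazin-2(1H)-one
Conditions: DDQ (1.0 equiv), 1,4-dioxane, 80 °C, 2 h
Reagents that add atoms: none
Why: DDQ dehydrogenation of the 3,6-dihydropyrazinone is driven by aromatisation and fixes the methoxy group on the carbon para to the lactam carbonyl; both stereocentres become sp2.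

Step 6
Reactants: 8 5-methoxy-3,6-dimethylpyrazin-2(1H)-one
Product: 9 6-(bromomethyl)-5-methoxy-3-methylpyrazin-2(1H)-one
Conditions: NBS (1.0 equiv), MeCN, 0 °C, dark, no acid; use directly
Reagents that add atoms: N-bromosuccinimide, O=C1CCC(=O)N1Br
Why: Electrophilic lateral (ene-type) bromination, as known for 5-substituted 6-methyluracils: Br+ adds to the electron-rich enamide/enol-ether C5=C6 bond to give an N1-stabilised acyliminium ion, the 6-methyl loses a proton and a 1,3-shift of bromide restores the aromatic ring, while the 3-methyl on the C=N carbon would need acid-catalysed enamine formation, which is not opened because no HBr is formed.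

Step 7
Reactants: 9 6-(bromomethyl)-5-methoxy-3-methylpyrazin-2(1H)-one (1.5 equiv), 5 rac-3-bromo-7-(3-methylbut-2-en-1-yl)indolin-2-one (1.0 equiv)
Product: 13 astepyrazinol B, via O-silyl bromide 10 (not isolated), via benzylic zinc bromide 11 (not isolated), via O-silyl coupling product 12 (not isolated)
Conditions: (i) MTBSTFA (1.1 equiv), THF, 40 °C, then evaporate; (ii) Zn dust, LiCl, THF, 0 °C; (iii) slow addition to 5, NiCl2·(MeOCH2CH2OMe) (10 mol%), (R,R)-i-Pr-Pybox (13 mol%), DMA/THF, −20 °C, 12 h; (iv) 10% aq. citric acid, THF, 0 °C
Reagents that add atoms: none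
Why: Proposed new method: an enantioconvergent nickel-catalysed Negishi coupling in which monovalent nickel abstracts bromine from racemic 5 to give a planar, captodatively stabilised C3 radical (both enantiomers converge), this radical is captured by the chiral pybox–nickel–alkyl species formed from 11, and reductive elimination forms the C3–CH2 bond and sets the (S) centre under base-free conditions at −20 °C, where the benzylic zinc halide is too weakly basic to deprotonate the lactam N–H or the product C3–H (the O-silyl group removes the acidic, basic-anion-forming pyrazinone N–H and is hydrolysed in the acidic work-up, which does not epimerise C3); the closest known reaction type is the nickel/pybox-catalysed stereoconvergent Negishi coupling of racemic secondary α-bromo amides with alkylzinc halides and of α-bromo ketones with arylzinc halides.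

**Compound list**

1 | 7-bromoisatin (7-bromoindoline-2,3-dione) | O=C1Nc2c(Br)cccc2C1=O | starting material
2 | rac-7-bromo-3-hydroxyindolin-2-one | O=C1Nc2c(Br)cccc2C1O | intermediate
3 | tributyl(3-methylbut-2-en-1-yl)stannane | CCCC[Sn](CCCC)(CCCC)CC=C(C)C | starting material
4 | rac-3-hydroxy-7-(3-methylbut-2-en-1-yl)indolin-2-one | O=C1Nc2c(CC=C(C)C)cccc2C1O | intermediate
5 | rac-3-bromo-7-(3-methylbut-2-en-1-yl)indolin-2-one | O=C1Nc2c(CC=C(C)C)cccc2C1Br | intermediate
6 | cyclo(L-Ala-L-Ala), (3S,6S)-3,6-dimethylpiperazine-2,5-dione | C[C@H]1C(=O)N[C@@H](C)C(=O)N1 | starting material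
7 | (3S,6S)-5-methoxy-3,6-dimethyl-3,6-dihydropyrazin-2(1H)-one | C[C@H]1C(OC)=N[C@@H](C)C(=O)N1 | intermediate
8 | 5-methoxy-3,6-dimethylpyrazin-2(1H)-one | COc1nc(C)c(=O)[nH]c1C | intermediate
9 | 6-(bromomethyl)-5-methoxy-3-methylpyrazin-2(1H)-one | COc1nc(C)c(=O)[nH]c1CBr | intermediate
10 | 2-(bromomethyl)-6-[(tert-butyldimethylsilyl)oxy]-3-methoxy-5-methylpyrazine | COc1nc(C)c(O[Si](C)(C)C(C)(C)C)nc1CBr | intermediate (not isolated)
11 | ({6-[(tert-butyldimethylsilyl)oxy]-3-methoxy-5-methylpyrazin-2-yl}methyl)zinc bromide | COc1nc(C)c(O[Si](C)(C)C(C)(C)C)nc1C[Zn]Br | intermediate (not isolated)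
12 | (3S)-3-({6-[(tert-butyldimethylsilyl)oxy]-3-methoxy-5-methylpyrazin-2-yl}methyl)-7-(3-methylbut-2-en-1-yl)indolin-2-one | COc1nc(C)c(O[Si](C)(C)C(C)(C)C)nc1C[C@@H]1C(=O)Nc2c(CC=C(C)C)cccc21 | intermediate (not isolated)
13 | astepyrazinol B, (3S)-3-[(3-methoxy-5-methyl-6-oxo-1,6-dihydropyrazin-2-yl)methyl]-7-(3-methylbut-2-en-1-yl)indolin-2-one | COc1nc(C)c(=O)[nH]c1C[C@@H]1C(=O)Nc2c(CC=C(C)C)cccc21 | target

**Totals**

Total step count: 7. Longest linear sequence: 4 steps (6 → 7 → 8 → 9 → 13, or 1 → 2 → 4 → 5 → 13).

**Steps most likely to fail, with fallbacks**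

Step 7 (key coupling). The risks are low enantioselectivity with an N–H lactam electrophile and a racemic background path by loss of HBr from 5 to the indol-2-one. The fallback separates bond formation from stereocontrol. It sets out from 5 and 11, which are coupled with an achiral catalyst (NiCl2·(MeOCH2CH2OMe) with 2,2'-bipyridine) to the racemic O-silyl coupling product F1. Without hydrolysis this is treated with TBSOTf and Et3N to give the 2-silyloxyindole bis-silyl ketene aminal F2, in which C3 is sp2. A catalytic enantioselective protonation (chiral BINOL-derived N-triflyl thiophosphoramide, phenol as the stoichiometric proton source, toluene, −78 °C) then sets C3, and the citric acid work-up removes the pyrazine silyl group, so the fallback comes back to the route at 13.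

Step 6 (site of lateral bromination). The risk is bromination at the 3-methyl instead of the 6-methyl. The fallback changes from ionic bromination of the free pyrazinone to a radical bromination steered by a polar effect. It sets out from 8, which is O-acylated with pivaloyl chloride and Et3N to 5-methoxy-3,6-dimethylpyrazin-2-yl pivalate F3. Wohl–Ziegler bromination (NBS, AIBN, PhCF3, 80 °C) then favours hydrogen abstraction from the methyl ortho to the donor OMe over the methyl ortho to the acyloxy group, giving 6-(bromomethyl)-5-methoxy-3-methylpyrazin-2-yl pivalate F4 after separation of the minor isomer. Zinc insertion (Zn, LiCl, THF) gives the pivalate-protected benzylic zinc bromide F5, which is coupled with 5 under the nickel/pybox conditions of step 7 to the (S)-configured coupled pivalate F6. Brief aminolysis with NH3 in MeOH at 0 °C cleaves the activated lactim ester, and the fallback comes back to the route at 13.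

Step 2 (prenyl transfer). The risk is a mixture of linear and branched prenyl products or slow coupling. The fallback builds the prenyl group in two stages. It sets out from 2, which undergoes Stille coupling with allyltributylstannane (Pd(PPh3)4, DMF, 90 °C) to rac-7-allyl-3-hydroxyindolin-2-one F7, where no allylic regiochemistry is at stake. Olefin cross-metathesis with excess 2-methylbut-2-ene (second-generation Grubbs catalyst, CH2Cl2, 40 °C) converts the allyl into the prenyl group, and the fallback comes back to the route at 4.

**Further compounds**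

F1 | step 7 | rac-3-({6-[(tert-butyldimethylsilyl)oxy]-3-methoxy-5-methylpyrazin-2-yl}methyl)-7-(3-methylbut-2-en-1-yl)indolin-2-one | COc1nc(C)c(O[Si](C)(C)C(C)(C)C)nc1CC1C(=O)Nc2c(CC=C(C)C)cccc21
F2 | step 7 | 2-[(tert-butyldimethylsilyl)oxy]-3-({6-[(tert-butyldimethylsilyl)oxy]-3-methoxy-5-methylpyrazin-2-yl}methyl)-7-(3-methylbut-2-en-1-yl)-1H-indole | COc1nc(C)c(O[Si](C)(C)C(C)(C)C)nc1Cc1c(O[Si](C)(C)C(C)(C)C)[nH]c2c(CC=C(C)C)cccc12
F3 | step 6 | 5-methoxy-3,6-dimethylpyrazin-2-yl pivalate | COc1nc(C)c(OC(=O)C(C)(C)C)nc1C
F4 | step 6 | 6-(bromomethyl)-5-methoxy-3-methylpyrazin-2-yl pivalate | COc1nc(C)c(OC(=O)C(C)(C)C)nc1CBr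
F5 | step 6 | {[3-methoxy-5-methyl-6-(pivaloyloxy)pyrazin-2-yl]methyl}zinc bromide | COc1nc(C)c(OC(=O)C(C)(C)C)nc1C[Zn]Br
F6 | step 6 | 5-methoxy-3-methyl-6-{[(3S)-7-(3-methylbut-2-en-1-yl)-2-oxoindolin-3-yl]methyl}pyrazin-2-yl pivalate | COc1nc(C)c(OC(=O)C(C)(C)C)nc1C[C@@H]1C(=O)Nc2c(CC=C(C)C)cccc21
F7 | step 2 | rac-7-allyl-3-hydroxyindolin-2-one | O=C1Nc2c(CC=C)cccc2C1O
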